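**Plan** (chain numbered C1 = ester carbonyl to C22 = terminal alkyne carbon; the ring is the 1,2-dioxane made of the O–O unit and C3–C6)
- Cuts: C13–C14 (alkyl–vinyl, B-alkyl Suzuki–Miyaura), then C11–C12 (Sonogashira), with C12=C13 supplied by (E)-1,2-dichloroethene as a two-carbon linchpin; then the ring O–C3 bond (intramolecular peroxide alkylation), the C6 peroxyketal (ozonolysis of a C6 methylidene in methanol) and C4–C5 (allyl Grignard on an epoxide).
- Forward: epoxide 4 and allyl Grignard 9 give carbinol 10; mesylation, ozonolysis and ring closure give the 1,2-dioxane; the side chain on C3 is taken to the methyl ester (17); chlorovinylation gives 19; union with the C14–C22 borane and desilylation finish the chain.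
- Stereochemistry: C3 comes from a hydrolytic kinetic resolution (R carbinol, inverted to 3S in the SN2 ring closure); C6 is set by acid equilibration of the peroxyketal to the anomer with axial methoxy (6R); the E alkene comes from (E)-1,2-dichloroethene with retention in both couplings.
- Enabling feature: the E C12=C13 alkene is conjugated to the C10≡C11 alkyne, so C13 can be carried as an activated chloroenyne terminus that zerovalent palladium enters readily, while the O–O bond of the saturated dioxane ring has no allylic or carbonyl activation.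

Key step: step 14

Remark: compounds 1, 5, 6, 18, 20 and 21 are taken as commercial; the ring closure of step 8 is assumed to give both C6 epimers, which acidic methanol should converge on the more stable 6R anomer.

**Step 1**
Reactants: 1 but-3-en-1-ol
Product: 2 tert-butyl(but-3-en-1-yloxy)diphenylsilane
Conditions: TBDPSCl, imidazole, CH2Cl2, 0 °C to rt
Reagents that add atoms: tert-butyl(chloro)diphenylsilane, CC(C)(C)[Si](Cl)(c1ccccc1)c1ccccc1
Why: Imidazole-promoted silyl ether formation on a primary alcohol is reliable, and the tert-butyldiphenylsilyl group is chosen because it should survive the acidic methanol of step 8.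

**Step 2**
Reactants: 2 tert-butyl(but-3-en-1-yloxy)diphenylsilane
Product: 3 racemic tert-butyl[2-(oxiran-2-yl)ethoxy]diphenylsilane
Conditions: mCPBA, CH2Cl2, 0 °C to rt
Reagents that add atoms: 3-chloroperbenzoic acid, OOC(=O)c1cccc(Cl)c1
Why: Prilezhaev epoxidation of the only alkene by the peracid should give the racemic terminal epoxide.

**Step 3**
Reactants: 3 racemic tert-butyl[2-(oxiran-2-yl)ethoxy]diphenylsilane
Product: 4 (S)-tert-butyl[2-(oxiran-2-yl)ethoxy]diphenylsilane
Conditions: (S,S)-(salen)Co(OAc) (0.5 mol%; salen = N,N'-bis(3,5-di-tert-butylsalicylidene)cyclohexane-1,2-diamine dianion, trivalent cobalt), H2O (0.55 equiv), THF, 0 °C to rt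
Reagents that add atoms: none
Why: Jacobsen hydrolytic kinetic resolution, run with the catalyst antipode that hydrolyses the R epoxide, should leave the S epoxide in high enantiomeric purity; this is the source of the C3 stereocenter.

**Step 4**
Reactants: 5 (4-bromobut-1-yn-1-yl)trimethylsilane; 6 3-chloro-2-(chloromethyl)prop-1-ene
Product: 8 [6-(chloromethyl)hept-6-en-1-yn-1-yl]trimethylsilane, via homopropargyl Grignard reagent 7 (not isolated)
Conditions: Mg, THF, 40 °C; then added to 6 (3 equiv), CuI (5 mol%), THF, −20 to 0 °C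
Reagents that add atoms: none
Why: Copper-catalysed allylic substitution by a Grignard reagent on the symmetric dichloride gives one product whether it runs SN2 or SN2', and the excess of 6 should hold back a second substitution.

**Step 5**
Reactants: 8 [6-(chloromethyl)hept-6-en-1-yn-1-yl]trimethylsilane; 4 (S)-tert-butyl[2-(oxiran-2-yl)ethoxy]diphenylsilane
Product: 10 (R)-1-[(tert-butyldiphenylsilyl)oxy]-6-methylidene-11-(trimethylsilyl)undec-10-yn-3-ol, via allylic Grignard reagent 9 (not isolated)
Conditions: Mg turnings (excess), THF, 0 °C, slow addition of 8; then CuI (10 mol%), 4, −30 to 0 °C; aq. NH4Cl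
Reagents that add atoms: none
Why: Copper-catalysed epoxide opening by an allylic Grignard reagent at the unsubstituted carbon forms C4–C5 without touching the stereocenter (S becomes R only through the change of priorities), and the two allyl termini are identical.

**Step 6**
Reactants: 10 (R)-1-[(tert-butyldiphenylsilyl)oxy]-6-methylidene-11-(trimethylsilyl)undec-10-yn-3-ol
Product: 11 (R)-1-[(tert-butyldiphenylsilyl)oxy]-6-methylidene-11-(trimethylsilyl)undec-10-yn-3-yl methanesulfonate
Conditions: MsCl, Et3N, CH2Cl2, 0 °C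
Reagents that add atoms: methanesulfonyl chloride, CS(=O)(=O)Cl
Why: Mesylate formation occurs at oxygen with retention and makes C3 the electrophile for the ring closure.

**Step 7**
Reactants: 11 (R)-1-[(tert-butyldiphenylsilyl)oxy]-6-methylidene-11-(trimethylsilyl)undec-10-yn-3-yl methanesulfonate
Product: 12 (3R)-1-[(tert-butyldiphenylsilyl)oxy]-6-hydroperoxy-6-methoxy-11-(trimethylsilyl)undec-10-yn-3-yl methanesulfonate (both C6 epimers)
Conditions: O3/O2, CH2Cl2/MeOH (4:1), −78 °C, Sudan Red 7B as end-point indicator; N2 purge, no reductant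
Reagents that add atoms: ozone, [O-][O+]=O; methanol, CO
Why: Ozonolysis in methanol (Criegee mechanism) splits the primary ozonide into formaldehyde and the more substituted ketone oxide at C6, which methanol traps as the hydroperoxyketal; the electron-rich 1,1-disubstituted alkene should react far faster than the silyl alkyne or the arenes.

**Step 8**
Reactants: 12 (3R)-1-[(tert-butyldiphenylsilyl)oxy]-6-hydroperoxy-6-methoxy-11-(trimethylsilyl)undec-10-yn-3-yl methanesulfonate (both C6 epimers)
Product: 14 tert-butyl{2-[(3S,6R)-6-methoxy-6-[5-(trimethylsilyl)pent-4-yn-1-yl]-1,2-dioxan-3-yl]ethoxy}diphenylsilane, via dioxane C6-epimer mixture 13 (not isolated)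
Conditions: KOtBu (1.05 equiv), 18-crown-6, THF, 0 °C; then MeOH, camphorsulfonic acid (0.2 equiv), rt
Reagents that add atoms: methanol, CO
Why: Intramolecular alkylation of the hydroperoxide (6-exo-tet SN2 at C3 with inversion, R to S) closes the 1,2-dioxane, and acid-catalysed peroxyketal exchange through the ring peroxycarbenium ion should then funnel both C6 epimers to the 6R anomer (methoxy axial by the anomeric effect, both carbon substituents equatorial).

**Step 9**
Reactants: 14 tert-butyl{2-[(3S,6R)-6-methoxy-6-[5-(trimethylsilyl)pent-4-yn-1-yl]-1,2-dioxan-3-yl]ethoxy}diphenylsilane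
Product: 15 2-[(3S,6R)-6-methoxy-6-(pent-4-yn-1-yl)-1,2-dioxan-3-yl]ethan-1-ol
Conditions: TBAF (2.5 equiv), THF, 0 °C to rt
Reagents that add atoms: none
Why: Fluoride-mediated desilylation cleaves the O–Si and the C(sp)–Si bond in one operation, and a saturated dialkyl peroxide with no acidifying group at C3–H should tolerate the mildly basic fluoride.

**Step 10**
Reactants: 15 2-[(3S,6R)-6-methoxy-6-(pent-4-yn-1-yl)-1,2-dioxan-3-yl]ethan-1-ol
Product: 16 2-[(3S,6R)-6-methoxy-6-(pent-4-yn-1-yl)-1,2-dioxan-3-yl]acetic acid
Conditions: TEMPO (0.2 equiv), PhI(OAc)2 (2.5 equiv), MeCN/aq. pH 7 phosphate buffer (1:1), rt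
Reagents that add atoms: water, O
Why: Oxoammonium (TEMPO/PhI(OAc)2) oxidation of the primary alcohol through the aldehyde hydrate gives the acid under buffered, oxidising conditions that should spare the peroxyketal, the O–O bond and the alkyne.

**Step 11**
Reactants: 16 2-[(3S,6R)-6-methoxy-6-(pent-4-yn-1-yl)-1,2-dioxan-3-yl]acetic acid
Product: 17 methyl 2-[(3S,6R)-6-methoxy-6-(pent-4-yn-1-yl)-1,2-dioxan-3-yl]acetate
Conditions: TMSCHN2 (1.5 equiv), toluene/MeOH (4:1), 0 °C
Reagents that add atoms: (trimethylsilyl)diazomethane, C[Si](C)(C)C=[N+]=[N-]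
Why: Methyl ester formation by diazomethane released from TMSCHN2 in methanol is neutral, so neither the base-sensitive β-peroxy ester nor the acid-sensitive peroxyketal should be disturbed.

**Step 12**
Reactants: 17 methyl 2-[(3S,6R)-6-methoxy-6-(pent-4-yn-1-yl)-1,2-dioxan-3-yl]acetate; 18 (E)-1,2-dichloroethene
Product: 19 methyl 2-[(3S,6R)-6-[(E)-7-chlorohept-6-en-4-yn-1-yl]-6-methoxy-1,2-dioxan-3-yl]acetate
Conditions: 18 (5 equiv), Pd(PPh3)4 (5 mol%), CuI (10 mol%), n-BuNH2 (2 equiv), Et2O, rt
Reagents that add atoms: none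
Why: Sonogashira coupling with a large excess of the dichloride should favour mono-coupling to the E chloroenyne with retention of geometry, and saturated 1,2-dioxanes are known to survive zerovalent palladium/CuI/amine conditions.

**Step 13**
Reactants: 20 ethynyltrimethylsilane; 21 7-bromohept-1-ene
Product: 23 trimethyl(non-8-en-1-yn-1-yl)silane, via lithium acetylide 22 (not isolated)
Conditions: n-BuLi (1.0 equiv), THF, −78 °C; then 21, DMPU, −78 °C to rt
Reagents that add atoms: none
Why: SN2 alkylation of a lithium acetylide by a primary bromide in a dipolar cosolvent builds the C14–C22 unit, with the silyl group masking the future C22–H.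

**Step 14**
Reactants: 23 trimethyl(non-8-en-1-yn-1-yl)silane; 19 methyl 2-[(3S,6R)-6-[(E)-7-chlorohept-6-en-4-yn-1-yl]-6-methoxy-1,2-dioxan-3-yl]acetate
Product: 25 methyl 2-[(3S,6R)-6-methoxy-6-[(E)-16-(trimethylsilyl)hexadec-6-en-4,15-diyn-1-yl]-1,2-dioxan-3-yl]acetate, via B-alkyl borane 24 (not isolated)
Conditions: 23 (1.6 equiv), 9-BBN (0.5 M in THF, 1.5 equiv), rt; then 3 M aq. K3PO4 (3 equiv), 19 (1.0 equiv), Pd(OAc)2 (5 mol%), SPhos (2-dicyclohexylphosphino-2',6'-dimethoxybiphenyl, 6 mol%), THF, rt to 40 °C
Reagents that add atoms: none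
Why: Anti-Markovnikov hydroboration of the terminal alkene of 23 by 9-BBN gives the primary borane 24, whose borate (formed with aqueous phosphate) transfers its primary alkyl group to the alkenylpalladium chloride that zerovalent palladium forms by insertion into the C13–Cl bond of 19, and reductive elimination then forges C13–C14. The closest known reaction type is the B-alkyl Suzuki–Miyaura coupling of an alkenyl halide. No ring is closed and no stereocenter is created; the E geometry of C12=C13 is inherited from (E)-1,2-dichloroethene because oxidative addition and reductive elimination both proceed with retention at the sp2 carbon. The step needs chemoselectivity for C–Cl over O–O, and this is secured by the chlorine sitting on the terminus of a 1-en-3-yne, whose conjugated alkyne accelerates oxidative addition, while the O–O bond of the saturated dioxane ring is an unactivated dialkyl peroxide/peroxyketal. Only the primary alkyl group leaves boron (the bicyclic secondary B–C bonds do not transfer), the bulky biaryl phosphine should let reductive elimination outrun β-hydride elimination, the silyl cap keeps C21≡C22 out of both hydroboration and alkynylation, and the excess of alkene over 9-BBN leaves no B–H to reach the peroxide. The mild aqueous phosphate should leave the methyl ester and C3 intact, because reversal of the O–C3 bond would require enolisation of the ester.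

**Step 15**
Reactants: 25 methyl 2-[(3S,6R)-6-methoxy-6-[(E)-16-(trimethylsilyl)hexadec-6-en-4,15-diyn-1-yl]-1,2-dioxan-3-yl]acetate
Product: 26 methyl 2-[(3S,6R)-6-[(E)-hexadec-6-en-4,15-diyn-1-yl]-6-methoxy-1,2-dioxan-3-yl]acetate (CNP0314169.1)
Conditions: AgNO3 (0.2 equiv), acetone/H2O (4:1), rt, dark
Reagents that add atoms: none
Why: Silver-catalysed protodesilylation of the alkynylsilane runs in neutral aqueous acetone, so neither retro-oxa-Michael opening of the β-peroxy ester nor ketal hydrolysis should intervene.

**Compound list**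
1 | but-3-en-1-ol | C=CCCO | starting material
2 | tert-butyl(but-3-en-1-yloxy)diphenylsilane | C=CCCO[Si](c1ccccc1)(c1ccccc1)C(C)(C)C | intermediate
3 | racemic tert-butyl[2-(oxiran-2-yl)ethoxy]diphenylsilane | CC(C)(C)[Si](OCCC1CO1)(c1ccccc1)c1ccccc1 | intermediate
4 | (S)-tert-butyl[2-(oxiran-2-yl)ethoxy]diphenylsilane | CC(C)(C)[Si](OCC[C@H]1CO1)(c1ccccc1)c1ccccc1 | intermediate
5 | (4-bromobut-1-yn-1-yl)trimethylsilane | C[Si](C)(C)C#CCCBr | starting material
6 | 3-chloro-2-(chloromethyl)prop-1-ene | C=C(CCl)CCl | starting material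
7 | [4-(trimethylsilyl)but-3-yn-1-yl]magnesium bromide | C[Si](C)(C)C#CCC[Mg]Br | intermediate
8 | [6-(chloromethyl)hept-6-en-1-yn-1-yl]trimethylsilane | C=C(CCl)CCCC#C[Si](C)(C)C | intermediate
9 | [2-methylidene-7-(trimethylsilyl)hept-6-yn-1-yl]magnesium chloride | C=C(C[Mg]Cl)CCCC#C[Si](C)(C)C | intermediate
10 | (R)-1-[(tert-butyldiphenylsilyl)oxy]-6-methylidene-11-(trimethylsilyl)undec-10-yn-3-ol | CC(C)(C)[Si](OCC[C@H](O)CCC(=C)CCCC#C[Si](C)(C)C)(c1ccccc1)c1ccccc1 | intermediate
11 | (R)-1-[(tert-butyldiphenylsilyl)oxy]-6-methylidene-11-(trimethylsilyl)undec-10-yn-3-yl methanesulfonate | CC(C)(C)[Si](OCC[C@H](OS(C)(=O)=O)CCC(=C)CCCC#C[Si](C)(C)C)(c1ccccc1)c1ccccc1 | intermediate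
12 | (3R)-1-[(tert-butyldiphenylsilyl)oxy]-6-hydroperoxy-6-methoxy-11-(trimethylsilyl)undec-10-yn-3-yl methanesulfonate (both C6 epimers) | CC(C)(C)[Si](OCC[C@H](OS(C)(=O)=O)CCC(OC)(OO)CCCC#C[Si](C)(C)C)(c1ccccc1)c1ccccc1 | intermediate
13 | tert-butyl{2-[(3S)-6-methoxy-6-[5-(trimethylsilyl)pent-4-yn-1-yl]-1,2-dioxan-3-yl]ethoxy}diphenylsilane (both C6 epimers) | CC(C)(C)[Si](OCC[C@@H]1CCC(OC)(CCCC#C[Si](C)(C)C)OO1)(c1ccccc1)c1ccccc1 | intermediate
14 | tert-butyl{2-[(3S,6R)-6-methoxy-6-[5-(trimethylsilyl)pent-4-yn-1-yl]-1,2-dioxan-3-yl]ethoxy}diphenylsilane | CC(C)(C)[Si](OCC[C@@H]1CC[C@@](OC)(CCCC#C[Si](C)(C)C)OO1)(c1ccccc1)c1ccccc1 | intermediate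
15 | 2-[(3S,6R)-6-methoxy-6-(pent-4-yn-1-yl)-1,2-dioxan-3-yl]ethan-1-ol | OCC[C@@H]1CC[C@@](OC)(CCCC#C)OO1 | intermediate
16 | 2-[(3S,6R)-6-methoxy-6-(pent-4-yn-1-yl)-1,2-dioxan-3-yl]acetic acid | OC(=O)C[C@@H]1CC[C@@](OC)(CCCC#C)OO1 | intermediate
17 | methyl 2-[(3S,6R)-6-methoxy-6-(pent-4-yn-1-yl)-1,2-dioxan-3-yl]acetate | COC(=O)C[C@@H]1CC[C@@](OC)(CCCC#C)OO1 | intermediate
18 | (E)-1,2-dichloroethene | Cl/C=C/Cl | starting material
19 | methyl 2-[(3S,6R)-6-[(E)-7-chlorohept-6-en-4-yn-1-yl]-6-methoxy-1,2-dioxan-3-yl]acetate | COC(=O)C[C@@H]1CC[C@@](OC)(CCCC#C/C=C/Cl)OO1 | intermediate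
20 | ethynyltrimethylsilane | C#C[Si](C)(C)C | starting material
21 | 7-bromohept-1-ene | C=CCCCCCBr | starting material
22 | lithium (trimethylsilyl)acetylide | [Li]C#C[Si](C)(C)C | intermediate
23 | trimethyl(non-8-en-1-yn-1-yl)silane | C=CCCCCCC#C[Si](C)(C)C | intermediate
24 | 9-[9-(trimethylsilyl)non-8-yn-1-yl]-9-borabicyclo[3.3.1]nonane | C[Si](C)(C)C#CCCCCCCCB1C2CCCC1CCC2 | intermediate
25 | methyl 2-[(3S,6R)-6-methoxy-6-[(E)-16-(trimethylsilyl)hexadec-6-en-4,15-diyn-1-yl]-1,2-dioxan-3-yl]acetate | COC(=O)C[C@@H]1CC[C@@](OC)(CCCC#C/C=C/CCCCCCCC#C[Si](C)(C)C)OO1 | intermediate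
26 | methyl 2-[(3S,6R)-6-[(E)-hexadec-6-en-4,15-diyn-1-yl]-6-methoxy-1,2-dioxan-3-yl]acetate | C#CCCCCCCC/C=C/C#CCCC[C@]1(OC)CC[C@@H](CC(=O)OC)OO1 | target

**Count**
Total steps: 15. Longest linear sequence: 13 steps (steps 1–3, 5–12, 14 and 15, from but-3-en-1-ol).

**Steps most likely to fail**

Step 14. The O–O bond could be cleaved reductively by the borane/phosphine/low-valent palladium mixture, oxidative addition into C–Cl could be slow enough for β-hydride elimination of the alkylpalladium to win, or the aqueous base could hydrolyse the ester. The fallback replaces the basic organoboron union by a base-free organozinc (Negishi) union. It sets out from 24 (made from 23 as in step 14) and comes back at 25. Oxidation of 24 with NaBO3·4H2O in THF/H2O should give 9-(trimethylsilyl)non-8-yn-1-ol F1. I2, PPh3 and imidazole in CH2Cl2 should convert this into (9-iodonon-1-yn-1-yl)trimethylsilane F2. Zinc dust with LiCl in THF should insert to give [9-(trimethylsilyl)non-8-yn-1-yl]zinc iodide F3, which is decanted from the excess metal so that no reducing zinc meets the peroxide. Coupling of F3 with 19 under Pd(PPh3)4 in THF/NMP at rt should then give 25.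

Step 8. E2 elimination of the secondary mesylate or fragmentation of the hydroperoxyketal anion could outrun the 6-exo-tet closure, and the acid treatment could open the ring or leave the C6 epimers unequilibrated. The fallback separates the SN2 event from the ring closure and lets the ring form by reversible ketalisation. It sets out from 11 and comes back at 14. Displacement of the mesylate by the cesium salt of 2-methoxypropan-2-yl hydroperoxide (CsOH, DMF, 0 °C to rt) should give, with inversion, tert-butyl{[(3S)-3-[(2-methoxypropan-2-yl)peroxy]-6-methylidene-11-(trimethylsilyl)undec-10-yn-1-yl]oxy}diphenylsilane F4. Ozonolysis in CH2Cl2 at −78 °C with Me2S work-up should give (9S)-11-[(tert-butyldiphenylsilyl)oxy]-9-[(2-methoxypropan-2-yl)peroxy]-1-(trimethylsilyl)undec-1-yn-6-one F5. Camphorsulfonic acid in methanol should unmask the secondary hydroperoxide, which adds to the C6 ketone and is methylated under thermodynamic control to give 14.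

Step 12. Coupling at both C–Cl bonds, oxidative dimerisation of the alkyne, or a slow reaction that leaves the peroxide exposed to copper and amine could erode the mono-coupling. The fallback reverses the order of the two unions, so that the dichloride meets the peroxide-free tail first. It sets out from 24 and 18 and comes back at 25, replacing steps 12 and 14. B-alkyl Suzuki–Miyaura coupling of 24 with 18 (5 equiv; Pd(OAc)2, SPhos, aq. K3PO4, THF) should give (E)-(11-chloroundec-10-en-1-yn-1-yl)trimethylsilane F6. Sonogashira coupling of F6 with 17 (PdCl2(PhCN)2, CuI, piperidine, rt) should then form C11–C12 and give 25.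

**Further compounds**
F1 | step 14 | 9-(trimethylsilyl)non-8-yn-1-ol | C[Si](C)(C)C#CCCCCCCCO
F2 | step 14 | (9-iodonon-1-yn-1-yl)trimethylsilane | C[Si](C)(C)C#CCCCCCCCI
F3 | step 14 | [9-(trimethylsilyl)non-8-yn-1-yl]zinc iodide | C[Si](C)(C)C#CCCCCCCC[Zn]I
F4 | step 8 | tert-butyl{[(3S)-3-[(2-methoxypropan-2-yl)peroxy]-6-methylidene-11-(trimethylsilyl)undec-10-yn-1-yl]oxy}diphenylsilane | CC(C)(C)[Si](OCC[C@@H](OOC(C)(C)OC)CCC(=C)CCCC#C[Si](C)(C)C)(c1ccccc1)c1ccccc1
F5 | step 8 | (9S)-11-[(tert-butyldiphenylsilyl)oxy]-9-[(2-methoxypropan-2-yl)peroxy]-1-(trimethylsilyl)undec-1-yn-6-one | CC(C)(C)[Si](OCC[C@@H](OOC(C)(C)OC)CCC(=O)CCCC#C[Si](C)(C)C)(c1ccccc1)c1ccccc1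
F6 | step 12 | (E)-(11-chloroundec-10-en-1-yn-1-yl)trimethylsilane | Cl/C=C/CCCCCCCC#C[Si](C)(C)C
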